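**Plan**

1. The target is numbered as a 7-oxabicyclo[4.1.0]hept-3-en-2-one: C1 (oxirane carbon bearing farnesyl), C2 (C=O), C3=C4 (C4 bears CH2OAc), C5 (CHOH), C6 (oxirane CH), O7.
2. Retrosynthesis: the acetate is exchanged for a silyl ether, then the carbocycle is cut at C1–C2 and at C4–C5 into two three-carbon halves: a (Z)-β-iodoacrylic acid (C2–C3–C4 with the CH2O branch) and an epoxy aldehyde carrying tin on its quaternary carbon (C5, C6, C1 with farnesyl).
3. Enabling feature: C1 is an oxirane carbon, so it can serve as a configurationally stable carbanion next to the future ketone, and the cis C3=C4 alkene of the six-membered ring holds C2 and C5 on the same side. Each half therefore has one donor end and one acceptor end, and the ring can close in one flask with the epoxide already in place.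
4. Forward: farnesyl bromide and propargyl alcohol give an enynol, then the (Z)-iodo alcohol, the (Z)-stannane, the epoxy alcohol and the epoxy aldehyde; a silyl propargyl ether gives the ynoic acid and the (Z)-iodo acid; the [3+3] annulation forms the only carbocycle (tin leaves there); desilylation and acetylation finish.
5. Stereochemistry: C1 and C6 come from a Sharpless epoxidation of the (Z)-vinylstannane (alkene geometry from trans-hydroalumination), C5 from Felkin–Anh addition to the epoxy aldehyde, and the (E,E) side chain from farnesyl bromide.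

Key step: step 8

Assumption: the target is the (1R,5R,6R) enantiomer as drawn (hydroxyl cis to the oxirane oxygen); prop-2-yn-1-ol, (2E,6E)-farnesyl bromide and tert-butyl(diphenyl)(prop-2-yn-1-yloxy)silane are bought.

**Route**

Step 1
Reactants: 1 prop-2-yn-1-ol; 2 (2E,6E)-1-bromo-3,7,11-trimethyldodeca-2,6,10-triene (farnesyl bromide)
Product: 3 (5E,9E)-6,10,14-trimethylpentadeca-5,9,13-trien-2-yn-1-ol
Conditions: CuI (10 mol %), K2CO3, NaI (cat.), DMF, rt
Reagents that add atoms: none
Why: Copper-catalysed alkylation of the terminal alkyne by the primary allylic bromide (SN2 at the CH2Br carbon) should give the skipped enynol with the (E,E) geometry of the chain untouched.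

Step 2
Reactants: 3 (5E,9E)-6,10,14-trimethylpentadeca-5,9,13-trien-2-yn-1-ol
Product: 4 (2Z,5E,9E)-3-iodo-6,10,14-trimethylpentadeca-2,5,9,13-tetraen-1-ol (iodine cis to CH2OH)
Conditions: NaAlH2(OCH2CH2OMe)2 (Red-Al), THF, 0 °C to rt; then I2, THF, −78 to 0 °C
Reagents that add atoms: iodine, II
Why: Hydroxyl-directed trans-hydroalumination of the propargylic alcohol followed by iodinolysis with retention should place iodine on C3 cis to the CH2OH group as a single regio- and stereoisomer, the isolated alkenes being inert.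

Step 3
Reactants: 4 (2Z,5E,9E)-3-iodo-6,10,14-trimethylpentadeca-2,5,9,13-tetraen-1-ol
Product: 5 (2Z,5E,9E)-6,10,14-trimethyl-3-(tributylstannyl)pentadeca-2,5,9,13-tetraen-1-ol (tin cis to CH2OH)
Conditions: n-BuLi (1 equiv), then t-BuLi (2 equiv), Et2O, −78 °C; then Bu3SnCl, −78 °C to rt
Reagents that add atoms: tributyltin chloride, CCCC[Sn](Cl)(CCCC)CCCC
Why: Iodine–lithium exchange on the lithium alkoxide and stannylation of the alkenyllithium both proceed with retention of alkene geometry, so tin ends cis to the hydroxymethyl group.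

Step 4
Reactants: 5 (2Z,5E,9E)-6,10,14-trimethyl-3-(tributylstannyl)pentadeca-2,5,9,13-tetraen-1-ol
Product: 6 [(2R,3S)-3-(tributylstannyl)-3-[(2E,6E)-3,7,11-trimethyldodeca-2,6,10-trien-1-yl]oxiran-2-yl]methanol (tin and CH2OH cis on the oxirane)
Conditions: Ti(OiPr)4, D-(−)-diethyl tartrate, t-BuOOH, 4 Å molecular sieves, CH2Cl2, −20 °C
Reagents that add atoms: tert-butyl hydroperoxide, CC(C)(C)OO
Why: Sharpless asymmetric epoxidation acts only on the allylic alcohol alkene, and the D-(−)-tartrate ligand (the series opposite to the one that gives (2S,3S)-epoxides from (E)-alk-2-en-1-ols) should deliver oxygen to the face that sets both oxirane centres, the future C1 and C6.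

Step 5
Reactants: 6 [(2R,3S)-3-(tributylstannyl)-3-[(2E,6E)-farnesyl]oxiran-2-yl]methanol
Product: 7 (2R,3S)-3-(tributylstannyl)-3-[(2E,6E)-3,7,11-trimethyldodeca-2,6,10-trien-1-yl]oxirane-2-carbaldehyde (tin and CHO cis)
Conditions: Dess–Martin periodinane, pyridine, CH2Cl2, 0 °C to rt
Reagents that add atoms: none
Why: Buffered Dess–Martin oxidation of the primary epoxy alcohol should give the epoxy aldehyde without touching the stannane, the oxirane or the trisubstituted alkenes, and the oxirane carbon cannot epimerize.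

Step 6
Reactants: 8 tert-butyl(diphenyl)(prop-2-yn-1-yloxy)silane
Product: 9 4-[(tert-butyldiphenylsilyl)oxy]but-2-ynoic acid
Conditions: n-BuLi, THF, −78 °C; then CO2; 1 M HCl work-up
Reagents that add atoms: carbon dioxide, O=C=O
Why: Deprotonation of the terminal alkyne and carboxylation with CO2 is a standard route to the ynoic acid.

Step 7
Reactants: 9 4-[(tert-butyldiphenylsilyl)oxy]but-2-ynoic acid
Product: 10 (2Z)-4-[(tert-butyldiphenylsilyl)oxy]-3-iodobut-2-enoic acid (iodine cis to CO2H)
Conditions: NaI, AcOH, 70 °C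
Reagents that add atoms: sodium iodide, [Na+].[I-]
Why: Conjugate addition of iodide and anti protonation (hydroiodination of an ynoic acid) should give the (Z)-β-iodoacrylic acid, which has the cis geometry that ring closure later needs.

Step 8
Reactants: 10 (2Z)-4-[(tert-butyldiphenylsilyl)oxy]-3-iodobut-2-enoic acid; 7 (2R,3S)-3-(tributylstannyl)-3-[(2E,6E)-farnesyl]oxirane-2-carbaldehyde
Product: 15 (1R,5R,6R)-4-{[(tert-butyldiphenylsilyl)oxy]methyl}-5-hydroxy-1-[(2E,6E)-3,7,11-trimethyldodeca-2,6,10-trien-1-yl]-7-oxabicyclo[4.1.0]hept-3-en-2-one, via dilithio acrylate 11 (not isolated), via stannyl adduct 12 (not isolated), via oxiranyllithium 13 (not isolated), via cyclic gem-diolate 14 (not isolated)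
Conditions: 10, t-BuLi (3 equiv), THF/Et2O/pentane, −100 °C; then 7, −100 to −78 °C; then n-BuLi (1.2 equiv), TMEDA, −90 to −50 °C; AcOH quench at −78 °C
Reagents that add atoms: none
Why: Proposed new method: deprotonation and iodine–lithium exchange of 10 should give the chelated (Z)-β-lithioacrylate 11, whose vinyl carbon adds to the aldehyde of 7 (bond C4–C5), and tin–lithium exchange on adduct 12 should then unmask the configurationally stable oxiranyllithium 13, which attacks the neighbouring lithium carboxylate (bond C1–C2) to give the gem-diolate 14, which collapses to the ketone only on quench so that no second addition can occur. The closest known reaction types are the carbonyl addition of lithium β-lithioacrylates, the trapping of oxiranyllithiums made by tin–lithium exchange with carbonyl electrophiles, and the Parham-type cycloacylation of an organolithium onto a lithium carboxylate; joining them in one flask as a [3+3] annulation is the new element. The six-membered ring closes in a 6-exo-trig mode, which is possible only because the carboxylate and the carbinol carbon are cis on the alkene and the lithium and the carbinol-bearing carbon are cis on the oxirane. The new stereocentre C5 is set in the addition by the Felkin–Anh (polar) preference for attack anti to the oxirane C–O bond of the α,β-epoxy aldehyde, which leads to the erythro adduct and so to the hydroxyl cis to the epoxide, while C1 and C6 are carried over from 7 because the oxiranyllithium reacts with retention. The step needs n-BuLi to exchange with tin faster than it adds to the carboxylate, which the low electrophilicity of a lithium carboxylate at −90 °C should secure, and it needs the vinyllithium to spare the stannane, which the much faster addition to the aldehyde should secure.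

Step 9
Reactants: 15 (1R,5R,6R)-4-{[(tert-butyldiphenylsilyl)oxy]methyl}-5-hydroxy-1-[(2E,6E)-farnesyl]-7-oxabicyclo[4.1.0]hept-3-en-2-one
Product: 16 (1R,5R,6R)-5-hydroxy-4-(hydroxymethyl)-1-[(2E,6E)-3,7,11-trimethyldodeca-2,6,10-trien-1-yl]-7-oxabicyclo[4.1.0]hept-3-en-2-one
Conditions: HF·pyridine, pyridine, THF, 0 °C to rt
Reagents that add atoms: none
Why: Fluoride-mediated cleavage of the silyl ether under pyridine buffering should free the primary alcohol without opening the oxirane or disturbing the γ-hydroxy enone.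

Step 10
Reactants: 16 (1R,5R,6R)-5-hydroxy-4-(hydroxymethyl)-1-[(2E,6E)-farnesyl]-7-oxabicyclo[4.1.0]hept-3-en-2-one
Product: 17 [(1R,5R,6R)-5-hydroxy-2-oxo-1-[(2E,6E)-3,7,11-trimethyldodeca-2,6,10-trien-1-yl]-7-oxabicyclo[4.1.0]hept-3-en-4-yl]methyl acetate (target)
Conditions: AcCl (1.05 equiv), 2,4,6-collidine, CH2Cl2, −78 °C
Reagents that add atoms: acetyl chloride, CC(Cl)=O
Why: Kinetically selective acylation of the primary allylic alcohol over the hindered secondary one, which is flanked by the oxirane and the substituted alkene, should give the monoacetate.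

**Compound list**

1 | prop-2-yn-1-ol | C#CCO | starting material
2 | (2E,6E)-1-bromo-3,7,11-trimethyldodeca-2,6,10-triene (farnesyl bromide) | BrC/C=C(\C)CC/C=C(\C)CCC=C(C)C | starting material
3 | (5E,9E)-6,10,14-trimethylpentadeca-5,9,13-trien-2-yn-1-ol | OCC#CC/C=C(\C)CC/C=C(\C)CCC=C(C)C | intermediate
4 | (2Z,5E,9E)-3-iodo-6,10,14-trimethylpentadeca-2,5,9,13-tetraen-1-ol | OC/C=C(\I)C/C=C(\C)CC/C=C(\C)CCC=C(C)C | intermediate
5 | (2Z,5E,9E)-6,10,14-trimethyl-3-(tributylstannyl)pentadeca-2,5,9,13-tetraen-1-ol | OC/C=C(\[Sn](CCCC)(CCCC)CCCC)C/C=C(\C)CC/C=C(\C)CCC=C(C)C | intermediate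
6 | [(2R,3S)-3-(tributylstannyl)-3-[(2E,6E)-farnesyl]oxiran-2-yl]methanol | OC[C@H]1O[C@@]1(C/C=C(\C)CC/C=C(\C)CCC=C(C)C)[Sn](CCCC)(CCCC)CCCC | intermediate
7 | (2R,3S)-3-(tributylstannyl)-3-[(2E,6E)-farnesyl]oxirane-2-carbaldehyde | O=C[C@H]1O[C@@]1(C/C=C(\C)CC/C=C(\C)CCC=C(C)C)[Sn](CCCC)(CCCC)CCCC | intermediate
8 | tert-butyl(diphenyl)(prop-2-yn-1-yloxy)silane | C#CCO[Si](C(C)(C)C)(c1ccccc1)c1ccccc1 | starting material
9 | 4-[(tert-butyldiphenylsilyl)oxy]but-2-ynoic acid | OC(=O)C#CCO[Si](C(C)(C)C)(c1ccccc1)c1ccccc1 | intermediate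
10 | (2Z)-4-[(tert-butyldiphenylsilyl)oxy]-3-iodobut-2-enoic acid | OC(=O)/C=C(\I)CO[Si](C(C)(C)C)(c1ccccc1)c1ccccc1 | intermediate
11 | lithium (2E)-4-[(tert-butyldiphenylsilyl)oxy]-3-lithiobut-2-enoate (dilithio acrylate, lithium cis to the carboxylate) | [Li]OC(=O)/C=C(\[Li])CO[Si](C(C)(C)C)(c1ccccc1)c1ccccc1 | intermediate
12 | dilithium (2Z,4R)-3-{[(tert-butyldiphenylsilyl)oxy]methyl}-4-oxido-4-[(2R,3S)-3-farnesyl-3-(tributylstannyl)oxiran-2-yl]but-2-enoate (erythro stannyl adduct) | [Li]OC(=O)/C=C(\[C@@H](O[Li])[C@H]1O[C@@]1(C/C=C(\C)CC/C=C(\C)CCC=C(C)C)[Sn](CCCC)(CCCC)CCCC)CO[Si](C(C)(C)C)(c1ccccc1)c1ccccc1 | intermediate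
13 | oxiranyllithium from 12 (lithium in place of tin, configuration retained) | [Li]OC(=O)/C=C(\[C@@H](O[Li])[C@H]1O[C@@]1(C/C=C(\C)CC/C=C(\C)CCC=C(C)C)[Li])CO[Si](C(C)(C)C)(c1ccccc1)c1ccccc1 | intermediate
14 | trilithium gem-diolate of the cyclized ketone (C2 carries two OLi, C5 carries OLi) | CC(C)(C)[Si](c1ccccc1)(c1ccccc1)OCC1=CC(O[Li])(O[Li])[C@]2(C/C=C(\C)CC/C=C(\C)CCC=C(C)C)O[C@@H]2[C@@H]1O[Li] | intermediate
15 | (1R,5R,6R)-4-{[(tert-butyldiphenylsilyl)oxy]methyl}-5-hydroxy-1-[(2E,6E)-farnesyl]-7-oxabicyclo[4.1.0]hept-3-en-2-one | CC(C)(C)[Si](c1ccccc1)(c1ccccc1)OCC1=CC(=O)[C@]2(C/C=C(\C)CC/C=C(\C)CCC=C(C)C)O[C@@H]2[C@@H]1O | intermediate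
16 | (1R,5R,6R)-5-hydroxy-4-(hydroxymethyl)-1-[(2E,6E)-farnesyl]-7-oxabicyclo[4.1.0]hept-3-en-2-one | OCC1=CC(=O)[C@]2(C/C=C(\C)CC/C=C(\C)CCC=C(C)C)O[C@@H]2[C@@H]1O | intermediate
17 | [(1R,5R,6R)-5-hydroxy-2-oxo-1-[(2E,6E)-farnesyl]-7-oxabicyclo[4.1.0]hept-3-en-4-yl]methyl acetate | CC(=O)OCC1=CC(=O)[C@]2(C/C=C(\C)CC/C=C(\C)CCC=C(C)C)O[C@@H]2[C@@H]1O | target

**Count and risks**

Total steps: 10. Longest linear sequence: 8 steps (steps 1–5, 8, 9, 10).

1. Step 8. The oxiranyllithium may decompose by α-elimination (carbenoid pathways) before it acylates the weakly electrophilic lithium carboxylate, n-BuLi may attack the carboxylate instead of tin, and the facial selectivity of the aldehyde addition may be only moderate. Fallback with known reactions, setting out from 10 and 7: the aldehyde addition is run alone (t-BuLi, then 7) and the dialkoxide is quenched with Et3SiOTf/2,6-lutidine; mild aqueous K2CO3 cleaves the silyl ester and leaves the (Z)-acid with a triethylsilyl-protected carbinol F1, at which stage carbinol epimers can be separated. Amide coupling (EDC, MeNHOMe·HCl, N-methylmorpholine) gives the Weinreb amide F2. Tin–lithium exchange (n-BuLi, TMEDA, THF, −90 °C) with Parham-type cyclization onto the more electrophilic Weinreb amide then gives the triethylsilyl ether F3, and PPTS in MeOH at 0 °C removes the triethylsilyl group in the presence of the TBDPS ether and returns to 15.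

2. Step 4. The bulky tributylstannyl group sits cis to the carbinol carbon and may slow the epoxidation or erode its face selectivity, and tin may be lost oxidatively. Fallback setting out from 5: hydroxyl-directed epoxidation with VO(acac)2 and t-BuOOH gives the racemic epoxy alcohol, that is 6 together with its enantiomer F4. A lipase-catalysed transesterification with vinyl acetate (enzyme chosen by screening to acylate the unwanted enantiomer) converts F4 into its acetate F5, which is separated, and the unreacted 6 rejoins the route at step 5.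

3. Step 9. Fluoride or adventitious acid may open the oxirane, or the γ-hydroxy epoxy enone may break down during desilylation. Fallback without a protecting group, setting out from 1: double deprotonation (n-BuLi, 2 equiv) and carboxylation gives 4-hydroxybut-2-ynoic acid F6, and NaI in AcOH gives (2Z)-4-hydroxy-3-iodobut-2-enoic acid F7, which cannot lactonize because its CH2OH group is trans to the carboxyl group. F7 is annulated with 7 under the conditions of step 8 with one more equivalent of t-BuLi (the side-chain alkoxide rides along as a lithium salt), which comes back to the route at 16 with no silyl ether to cleave.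

**Further compounds**

F1 | step 8 | (2Z,4R)-3-{[(tert-butyldiphenylsilyl)oxy]methyl}-4-[(triethylsilyl)oxy]-4-[(2R,3S)-3-farnesyl-3-(tributylstannyl)oxiran-2-yl]but-2-enoic acid | OC(=O)/C=C(\[C@@H](O[Si](CC)(CC)CC)[C@H]1O[C@@]1(C/C=C(\C)CC/C=C(\C)CCC=C(C)C)[Sn](CCCC)(CCCC)CCCC)CO[Si](C(C)(C)C)(c1ccccc1)c1ccccc1
F2 | step 8 | N-methoxy-N-methyl amide of F1 | CON(C)C(=O)/C=C(\[C@@H](O[Si](CC)(CC)CC)[C@H]1O[C@@]1(C/C=C(\C)CC/C=C(\C)CCC=C(C)C)[Sn](CCCC)(CCCC)CCCC)CO[Si](C(C)(C)C)(c1ccccc1)c1ccccc1
F3 | step 8 | triethylsilyl ether of 15 at the C5 hydroxyl | CC(C)(C)[Si](c1ccccc1)(c1ccccc1)OCC1=CC(=O)[C@]2(C/C=C(\C)CC/C=C(\C)CCC=C(C)C)O[C@@H]2[C@@H]1O[Si](CC)(CC)CC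
F4 | step 4 | [(2S,3R)-3-(tributylstannyl)-3-[(2E,6E)-farnesyl]oxiran-2-yl]methanol (enantiomer of 6) | OC[C@@H]1O[C@]1(C/C=C(\C)CC/C=C(\C)CCC=C(C)C)[Sn](CCCC)(CCCC)CCCC
F5 | step 4 | [(2S,3R)-3-(tributylstannyl)-3-[(2E,6E)-farnesyl]oxiran-2-yl]methyl acetate | CC(=O)OC[C@@H]1O[C@]1(C/C=C(\C)CC/C=C(\C)CCC=C(C)C)[Sn](CCCC)(CCCC)CCCC
F6 | step 9 | 4-hydroxybut-2-ynoic acid | OCC#CC(O)=O
F7 | step 9 | (2Z)-4-hydroxy-3-iodobut-2-enoic acid | OC(=O)/C=C(\I)CO
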